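Ring B of the hydrindane (indane numbering: C3a angular-methyl carbon, C4 CHBr, C7 tertiary carbinol, C7a) is disconnected at C3a–C4 and C6–C7, which excises C4–C5–C6 as acrolein. In one operation TiCl4 should stitch acrolein onto an acetyl-bearing cyclopentenylsilane: Hosomi–Sakurai attack of C3a on the aldehyde, Prins closure of the vinyl terminus C6 onto the acetyl carbon C7, and a 1,2-hydride shift that leaves C4 as a ketone. The step exploits the 1,4-relationship of the heteroatom-bearing carbons C4 and C7 across ring B, with C4 next to quaternary C3a. C4=O is later converted into the equatorial bromide, and the side ring is closed by a bromonium cyclisation.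

Key step: step 5

Numbering: bicyclic compounds are numbered as indanes (C1 carries the side chain, C2 the secondary hydroxyl, C3a the angular methyl, C4 the bromine, C7 the tertiary hydroxyl, C7a the ring-fusion hydrogen); the side ring is numbered C1′ (carbinol), C3′ (gem-dimethyl), C4′ (bromine).
Assumption: the aldol condensation of 4 is taken to close through the methylene remote from silicon, and the kinetic protonation of dienolate 6 to occur on the face opposite silicon.

Step 1
Reactants: 1 hex-5-en-2-one; 2 but-3-en-2-one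
Product: 3 (3E)-oct-3-ene-2,7-dione
Conditions: second-generation Grubbs catalyst RuCl2(=CHPh)(PCy3)(H2IMes) (2 mol%), 2 (3 equiv), CH2Cl2, 40 °C
Reagents that add atoms: none
Why: Olefin cross-metathesis of a terminal alkene with an electron-poor vinyl ketone should give the E-enone selectively, with loss of ethene.

Step 2
Reactants: 3 (3E)-oct-3-ene-2,7-dione
Product: 4 (4R)-4-[dimethyl(phenyl)silyl]octane-2,7-dione
Conditions: PhMe2Si–B(pin) (1.1 equiv), CuCl (5 mol%), NaOt-Bu (10 mol%), chiral C1-symmetric N-heterocyclic carbene ligand (from its imidazolinium salt, 6 mol%), THF, −78 °C; then aq. NH4Cl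
Reagents that add atoms: 2-[dimethyl(phenyl)silyl]-4,4,5,5-tetramethyl-1,3,2-dioxaborolane, C[Si](C)(c1ccccc1)B1OC(C)(C)C(C)(C)O1
Why: Copper-catalysed enantioselective conjugate silylation with a silylboronate should add silicon only to the enone β-carbon, the ligand setting the silicon-bearing centre as (R).

Step 3
Reactants: 4 (4R)-4-[dimethyl(phenyl)silyl]octane-2,7-dione
Product: 5 1-[(4S)-4-[dimethyl(phenyl)silyl]-2-methylcyclopent-1-en-1-yl]ethan-1-one
Conditions: pyrrolidine (20 mol%), AcOH (20 mol%), toluene, 60 °C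
Reagents that add atoms: none
Why: Intramolecular aldol condensation of the 1,6-diketone, the methylene remote from silicon attacking the other ketone, should give the 1-acetyl-2-methylcyclopentene and leave the silicon-bearing centre untouched.

Step 4
Reactants: 5 1-[(4S)-4-[dimethyl(phenyl)silyl]-2-methylcyclopent-1-en-1-yl]ethan-1-one
Product: 7 1-[(1S,4R)-4-[dimethyl(phenyl)silyl]-2-methylcyclopent-2-en-1-yl]ethan-1-one, via potassium dienolate 6 (not isolated)
Conditions: KOt-Bu (1.2 equiv), THF/t-BuOH, 0 °C; then inverse addition to AcOH/THF, −78 °C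
Reagents that add atoms: none
Why: Deconjugation by kinetic α-protonation of the extended dienolate should give the β,γ-unsaturated ketone, now an allylsilane, the proton entering anti to the silyl group so that acetyl and silyl end cis (new centre S).

Step 5
Reactants: 7 1-[(1S,4R)-4-[dimethyl(phenyl)silyl]-2-methylcyclopent-2-en-1-yl]ethan-1-one; 8 prop-2-enal
Product: 10 (3aS,7R,7aS)-7-hydroxy-3a,7-dimethyl-1,3a,5,6,7,7a-hexahydro-4H-inden-4-one, via titanium alkoxide of the Sakurai adduct 9 (not isolated)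
Conditions: TiCl4 (2.2 equiv), 8 (1.5 equiv), CH2Cl2, −78 °C to −20 °C; then aq. NaHCO3
Reagents that add atoms: none
Why: Proposed new method: the TiCl4-activated aldehyde carbon of acrolein (future C4) is attacked by the γ-carbon of the allylsilane (future C3a) in an anti-SE2′ Hosomi–Sakurai addition to give alkoxide 9, whose vinyl terminus (future C6) then adds to the titanium-activated acetyl carbonyl (future C7) in a Prins cyclisation, and the secondary C5 cation is quenched by a 1,2-hydride shift from the carbinol carbon, which unveils the C4 ketone. The closest known reaction types are the Hosomi–Sakurai allylation of aldehydes and Prins–pinacol or Lewis-acid carbonyl–ene cyclisations, whereas the tandem with acrolein as a three-carbon linchpin is not described. Ring B closes in a 6-endo-trig chair in which the new C3a–C4 bond and the C7a–C7 bond are both equatorial on the five-membered ring, so the ring fusion is trans. C3a is set by attack anti to silicon and therefore anti to the cis acetyl group, C7 by the chair in which the acetyl methyl stays equatorial to avoid a 1,3-diaxial clash with the C3a methyl so that the C–O bond becomes axial, and C7a is carried over from 7. The step needs the aldehyde to react before the ketone and in 1,2-fashion, which the far higher electrophilicity of the TiCl4–aldehyde complex should secure, and it needs hydride shift to beat chloride capture, which a syn-selective addition placing the carbinol hydrogen axial and antiperiplanar to the empty orbital at C5 should secure.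

Step 6
Reactants: 10 (3aS,7R,7aS)-7-hydroxy-3a,7-dimethyl-1,3a,5,6,7,7a-hexahydro-4H-inden-4-one
Product: 11 (3aS,7R,7aS)-7-hydroxy-3a,7-dimethyl-3a,6,7,7a-tetrahydro-1H-inden-4-yl trifluoromethanesulfonate
Conditions: KN(SiMe3)2 (2.2 equiv), THF, −78 °C; then PhNTf2 (1.1 equiv)
Reagents that add atoms: N-phenylbis(trifluoromethanesulfonimide), O=S(=O)(N(c1ccccc1)S(=O)(=O)C(F)(F)F)C(F)(F)F
Why: Enol triflate formation is regiospecific because the ketone can enolise only towards C5 (C3a is quaternary), and the hindered tertiary alkoxide should not be triflated.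

Step 7
Reactants: 11 (3aS,7R,7aS)-7-hydroxy-3a,7-dimethyl-3a,6,7,7a-tetrahydro-1H-inden-4-yl trifluoromethanesulfonate
Product: 12 (3aS,7R,7aS)-4-bromo-3a,7-dimethyl-3a,6,7,7a-tetrahydro-1H-inden-7-ol
Conditions: Ni(cod)2 (10 mol%), LiBr (3 equiv), THF/DMA, 25 °C
Reagents that add atoms: lithium bromide, [Li+].[Br-]
Why: Nickel-catalysed halogen exchange of the enol triflate (oxidative addition, triflate–bromide exchange, reductive elimination) should give the alkenyl bromide with the double bond in place.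

Step 8
Reactants: 12 (3aS,7R,7aS)-4-bromo-3a,7-dimethyl-3a,6,7,7a-tetrahydro-1H-inden-7-ol
Product: 14 (3aS,7R,7aS)-4-bromo-7-hydroxy-3a,7-dimethyl-1,3,3a,6,7,7a-hexahydro-2H-inden-2-one, via C2 alkylborane 13 (not isolated)
Conditions: BH3·SMe2 (2 equiv), THF, 0 °C; then pyridinium chlorochromate (3 equiv), CH2Cl2, 40 °C
Reagents that add atoms: pyridinium chlorochromate, [O-][Cr](=O)(=O)Cl.c1cc[nH+]cc1
Why: Hydroboration of the disubstituted cyclopentene should place boron at C2, away from quaternary C3a, while the electron-poor bromoalkene reacts more slowly, and direct chromate oxidation of the organoborane gives the C2 ketone.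

Step 9
Reactants: 14 (3aS,7R,7aS)-4-bromo-7-hydroxy-3a,7-dimethyl-1,3,3a,6,7,7a-hexahydro-2H-inden-2-one
Product: 15 (3aS,4S,7R,7aS)-4-bromo-7-hydroxy-3a,7-dimethyloctahydro-2H-inden-2-one
Conditions: Mn(dpm)3 (10 mol%), PhSiH3 (2 equiv), t-BuOOH (1.5 equiv), i-PrOH, 25 °C
Reagents that add atoms: none
Why: Radical hydrogenation by metal-hydride hydrogen-atom transfer should reduce the bromoalkene without loss of bromine, the α-bromo radical at C4 taking its hydrogen axially on the face opposite the C3a methyl so that bromine ends equatorial (4S).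

Step 10
Reactants: 16 6-methylhept-5-en-2-one
Product: 17 N′-(6-methylhept-5-en-2-ylidene)-2,4,6-tri(propan-2-yl)benzenesulfonohydrazide
Conditions: 2,4,6-tri(propan-2-yl)benzenesulfonohydrazide, MeOH, HCl (cat.), 25 °C
Reagents that add atoms: 2,4,6-tri(propan-2-yl)benzenesulfonohydrazide, CC(C)c1cc(C(C)C)c(c(c1)C(C)C)S(=O)(=O)NN
Why: Condensation of the methyl ketone with the arenesulfonylhydrazide gives the hydrazone needed for the Shapiro reaction.

Step 11
Reactants: 17 N′-(6-methylhept-5-en-2-ylidene)-2,4,6-tri(propan-2-yl)benzenesulfonohydrazide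
Product: 19 6-methyl-2-methylidenehept-5-enal, via vinyllithium 18 (not isolated)
Conditions: n-BuLi (2.2 equiv), TMEDA, hexane/THF, −78 to 0 °C; then DMF, −78 °C; then aq. NH4Cl
Reagents that add atoms: N,N-dimethylformamide, CN(C)C=O
Why: In the Shapiro reaction, deprotonation at the methyl group followed by loss of sulfinate and N2 gives the 1-alken-2-yllithium, which DMF formylates to the α-methylene aldehyde.

Step 12
Reactants: 15 (3aS,4S,7R,7aS)-4-bromo-7-hydroxy-3a,7-dimethyloctahydro-2H-inden-2-one; 19 6-methyl-2-methylidenehept-5-enal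
Product: 22 (1R,3aS,4S,7R,7aS)-4-bromo-7-hydroxy-1-[(1R)-1-hydroxy-6-methyl-2-methylidenehept-5-en-1-yl]-3a,7-dimethyloctahydro-2H-inden-2-one, via lithium enolate 20 (not isolated), via zirconium enolate 21 (not isolated)
Conditions: LiN(i-Pr)2 (2.2 equiv), THF, −78 °C; Cp2ZrCl2 (1.2 equiv), −78 °C; then 19; then aq. NH4Cl
Reagents that add atoms: none
Why: In this directed aldol addition, kinetic deprotonation at C1 (C3 is neopentylic), transmetalation to the zirconium enolate and syn-selective 1,2-addition to the enal on the enolate face opposite the axial C3a methyl should set C1 (R) and the carbinol carbon (R).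

Step 13
Reactants: 22 (1R,3aS,4S,7R,7aS)-4-bromo-7-hydroxy-1-[(1R)-1-hydroxy-6-methyl-2-methylidenehept-5-en-1-yl]-3a,7-dimethyloctahydro-2H-inden-2-one
Product: 23 (1R)-1-[(1R,3aS,4S,7R,7aS)-4-bromo-7-hydroxy-3a,7-dimethyl-2-oxooctahydro-1H-inden-1-yl]-6-methyl-2-methylidenehept-5-en-1-yl acetate
Conditions: Ac2O, pyridine, DMAP (cat.), CH2Cl2, 0 °C
Reagents that add atoms: acetic anhydride, CC(=O)OC(C)=O
Why: Acylation should take place only at the secondary allylic alcohol, because the tertiary C7 hydroxyl is too hindered to react.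

Step 14
Reactants: 23 (1R)-1-[(1R,3aS,4S,7R,7aS)-4-bromo-7-hydroxy-3a,7-dimethyl-2-oxooctahydro-1H-inden-1-yl]-6-methyl-2-methylidenehept-5-en-1-yl acetate
Product: 25 (R)-[(1R,3aS,4S,7R,7aS)-4-bromo-7-hydroxy-3a,7-dimethyl-2-oxooctahydro-1H-inden-1-yl][(1R,4S)-4-bromo-1-hydroxy-3,3-dimethylcyclohexyl]methyl acetate, via spiro dioxolanylium ion 24 (not isolated)
Conditions: Et2SBr·SbCl5Br (1.1 equiv), MeNO2, −25 °C; then H2O/NaHCO3
Reagents that add atoms: bromodiethylsulfonium bromopentachloroantimonate, CC[S+](Br)CC.Cl[Sb-](Cl)(Cl)(Cl)(Cl)Br; water, O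
Why: In this bromonium-induced cation–olefin cyclisation the trisubstituted alkene takes Br+, the 1,1-disubstituted alkene closes the six-membered ring through a 6-endo chair with bromine equatorial, and the C1′ cation is captured axially by the neighbouring acetate, whose place on the carbinol carbon should relay its configuration to C1′ (R) and C4′ (S) before hydrolysis to the tertiary alcohol and secondary acetate.

Step 15
Reactants: 25 (R)-[(1R,3aS,4S,7R,7aS)-4-bromo-7-hydroxy-3a,7-dimethyl-2-oxooctahydro-1H-inden-1-yl][(1R,4S)-4-bromo-1-hydroxy-3,3-dimethylcyclohexyl]methyl acetate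
Product: 26 (R)-[(1S,2R,3aS,4S,7R,7aS)-4-bromo-2,7-dihydroxy-3a,7-dimethyloctahydro-1H-inden-1-yl][(1R,4S)-4-bromo-1-hydroxy-3,3-dimethylcyclohexyl]methyl acetate
Conditions: (S)-2-methyl-CBS-oxazaborolidine (20 mol%), BH3·SMe2 (1.5 equiv), THF, −20 °C; then MeOH
Reagents that add atoms: none
Why: In the Corey–Bakshi–Shibata reduction the catalyst should deliver hydride to the ketone face cis to the C3a methyl, against the substrate bias, giving the axial (2R) alcohol cis to the C1 substituent.

Compound list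
1 | hex-5-en-2-one | CC(=O)CCC=C | starting material
2 | but-3-en-2-one | CC(=O)C=C | starting material
3 | (3E)-oct-3-ene-2,7-dione | CC(=O)/C=C/CCC(C)=O | intermediate
4 | (4R)-4-[dimethyl(phenyl)silyl]octane-2,7-dione | CC(=O)C[C@H]([Si](C)(C)c1ccccc1)CCC(C)=O | intermediate
5 | 1-[(4S)-4-[dimethyl(phenyl)silyl]-2-methylcyclopent-1-en-1-yl]ethan-1-one | CC(=O)C1=C(C)C[C@H]([Si](C)(C)c2ccccc2)C1 | intermediate
6 | potassium dienolate of 5 (potassium 1-[(4R)-4-[dimethyl(phenyl)silyl]-2-methylcyclopent-2-en-1-ylidene]ethan-1-olate) | [K+].CC([O-])=C1C(C)=C[C@H]([Si](C)(C)c2ccccc2)C1 | intermediate (not isolated)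
7 | 1-[(1S,4R)-4-[dimethyl(phenyl)silyl]-2-methylcyclopent-2-en-1-yl]ethan-1-one | CC(=O)[C@H]1C[C@@H]([Si](C)(C)c2ccccc2)C=C1C | intermediate
8 | prop-2-enal | C=CC=O | starting material
9 | trichlorotitanium alkoxide of 1-[(1S,2S)-2-[(1S)-1-hydroxyprop-2-en-1-yl]-2-methylcyclopent-3-en-1-yl]ethan-1-one | CC(=O)[C@H]1CC=C[C@]1(C)[C@@H](O[Ti](Cl)(Cl)Cl)C=C | intermediate (not isolated)
10 | (3aS,7R,7aS)-7-hydroxy-3a,7-dimethyl-1,3a,5,6,7,7a-hexahydro-4H-inden-4-one | C1C=C[C@]2(C)C(=O)CC[C@@](C)(O)[C@@H]12 | intermediate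
11 | (3aS,7R,7aS)-7-hydroxy-3a,7-dimethyl-3a,6,7,7a-tetrahydro-1H-inden-4-yl trifluoromethanesulfonate | C1C=C[C@]2(C)C(OS(=O)(=O)C(F)(F)F)=CC[C@@](C)(O)[C@@H]12 | intermediate
12 | (3aS,7R,7aS)-4-bromo-3a,7-dimethyl-3a,6,7,7a-tetrahydro-1H-inden-7-ol | C1C=C[C@]2(C)C(Br)=CC[C@@](C)(O)[C@@H]12 | intermediate
13 | C2 alkylborane from hydroboration of 12 (boron on the face opposite the C3a methyl) | C1[C@H](B)C[C@]2(C)C(Br)=CC[C@@](C)(O)[C@@H]12 | intermediate (not isolated)
14 | (3aS,7R,7aS)-4-bromo-7-hydroxy-3a,7-dimethyl-1,3,3a,6,7,7a-hexahydro-2H-inden-2-one | C1C(=O)C[C@]2(C)C(Br)=CC[C@@](C)(O)[C@@H]12 | intermediate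
15 | (3aS,4S,7R,7aS)-4-bromo-7-hydroxy-3a,7-dimethyloctahydro-2H-inden-2-one | C1C(=O)C[C@]2(C)[C@@H](Br)CC[C@@](C)(O)[C@@H]12 | intermediate
16 | 6-methylhept-5-en-2-one | CC(=O)CCC=C(C)C | starting material
17 | N′-(6-methylhept-5-en-2-ylidene)-2,4,6-tri(propan-2-yl)benzenesulfonohydrazide | CC(CCC=C(C)C)=NNS(=O)(=O)c1c(C(C)C)cc(C(C)C)cc1C(C)C | intermediate
18 | (6-methylhepta-1,5-dien-2-yl)lithium | [Li]C(=C)CCC=C(C)C | intermediate (not isolated)
19 | 6-methyl-2-methylidenehept-5-enal | C=C(C=O)CCC=C(C)C | intermediate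
20 | dilithium C1-enolate and C7-alkoxide of 15 | C1=C(O[Li])C[C@]2(C)[C@@H](Br)CC[C@@](C)(O[Li])[C@@H]12 | intermediate (not isolated)
21 | chlorobis(cyclopentadienyl)zirconium C1-enolate of 15 (lithium C7-alkoxide) | C1=C(O[Zr](Cl)(C3C=CC=C3)C3C=CC=C3)C[C@]2(C)[C@@H](Br)CC[C@@](C)(O[Li])[C@@H]12 | intermediate (not isolated)
22 | (1R,3aS,4S,7R,7aS)-4-bromo-7-hydroxy-1-[(1R)-1-hydroxy-6-methyl-2-methylidenehept-5-en-1-yl]-3a,7-dimethyloctahydro-2H-inden-2-one | O[C@H]([C@@H]1C(=O)C[C@]2(C)[C@@H](Br)CC[C@@](C)(O)[C@@H]12)C(=C)CCC=C(C)C | intermediate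
23 | (1R)-1-[(1R,3aS,4S,7R,7aS)-4-bromo-7-hydroxy-3a,7-dimethyl-2-oxooctahydro-1H-inden-1-yl]-6-methyl-2-methylidenehept-5-en-1-yl acetate | CC(=O)O[C@H]([C@@H]1C(=O)C[C@]2(C)[C@@H](Br)CC[C@@](C)(O)[C@@H]12)C(=C)CCC=C(C)C | intermediate
24 | spiro 2-methyl-1,3-dioxolan-2-ylium ion linking the acetoxy carbon and C1′ of the new bromocyclohexane (bromopentachloroantimonate salt) | CC1=[O+][C@@]2(CC[C@H](Br)C(C)(C)C2)[C@H](O1)[C@@H]3C(=O)C[C@]4(C)[C@@H](Br)CC[C@@](C)(O)[C@@H]34.Cl[Sb-](Cl)(Cl)(Cl)(Cl)Br | intermediate (not isolated)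
25 | (R)-[(1R,3aS,4S,7R,7aS)-4-bromo-7-hydroxy-3a,7-dimethyl-2-oxooctahydro-1H-inden-1-yl][(1R,4S)-4-bromo-1-hydroxy-3,3-dimethylcyclohexyl]methyl acetate | CC(=O)O[C@H]([C@@H]1C(=O)C[C@]2(C)[C@@H](Br)CC[C@@](C)(O)[C@@H]12)[C@@]1(O)CC[C@H](Br)C(C)(C)C1 | intermediate
26 | (R)-[(1S,2R,3aS,4S,7R,7aS)-4-bromo-2,7-dihydroxy-3a,7-dimethyloctahydro-1H-inden-1-yl][(1R,4S)-4-bromo-1-hydroxy-3,3-dimethylcyclohexyl]methyl acetate | CC(=O)O[C@H]([C@@H]1[C@H](O)C[C@]2(C)[C@@H](Br)CC[C@@](C)(O)[C@@H]12)[C@@]1(O)CC[C@H](Br)C(C)(C)C1 | target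

Total step count: 15. Longest linear sequence: 13 steps (steps 1–9 and 12–15); steps 10–11 make the side-chain aldehyde.

Steps most likely to fail

Step 5. The Prins closure onto the ketone may not take place, the C5 cation may be captured by chloride instead of undergoing the hydride shift, or the facial selectivity at C7 may be poor. The fallback sets out from 7 and comes back at 10. Hosomi–Sakurai addition of 7 to acrolein (TiCl4, CH2Cl2, −78 °C, quenched cold) should give the allylic alcohol 1-[(1S,2S)-2-[(1S)-1-hydroxyprop-2-en-1-yl]-2-methylcyclopent-3-en-1-yl]ethan-1-one F1. Dess–Martin oxidation then gives the vinyl ketone 1-[(1S,5S)-5-acetyl-1-methylcyclopent-2-en-1-yl]prop-2-en-1-one F2. SmI2 (THF, t-BuOH, −78 °C) should close ring B by a 6-endo ketyl–olefin reductive cyclisation to 10.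

Step 14. Bromonium formation may show poor facial selectivity relative to the existing stereocentres, or the C1′ cation may lose a proton instead of being captured. The fallback sets out from 23 and comes back at 25. Cyclisation with Hg(OCOCF3)2 (MeNO2, 0 °C), then aqueous KBr, should give the organomercurial (R)-[(1R,3aS,4S,7R,7aS)-4-bromo-7-hydroxy-3a,7-dimethyl-2-oxooctahydro-1H-inden-1-yl][(1R,4S)-4-(bromomercurio)-1-hydroxy-3,3-dimethylcyclohexyl]methyl acetate F3. Brominolysis (Br2, LiBr, pyridine, O2) then replaces mercury by bromine to give 25.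

Step 15. Hydride may be delivered from the less hindered face, opposite the C3a methyl, giving the C2 epimer. The fallback sets out from 25 and comes back at 26. NaBH4 (MeOH, −40 °C) should give the epimeric alcohol (R)-[(1S,2S,3aS,4S,7R,7aS)-4-bromo-2,7-dihydroxy-3a,7-dimethyloctahydro-1H-inden-1-yl][(1R,4S)-4-bromo-1-hydroxy-3,3-dimethylcyclohexyl]methyl acetate F4. Mitsunobu inversion with 4-nitrobenzoic acid (PPh3, DIAD, THF) gives (1S,2R,3aS,4S,7R,7aS)-1-[(R)-acetoxy[(1R,4S)-4-bromo-1-hydroxy-3,3-dimethylcyclohexyl]methyl]-4-bromo-7-hydroxy-3a,7-dimethyloctahydro-1H-inden-2-yl 4-nitrobenzoate F5. K2CO3 in MeOH at 0 °C should cleave the activated nitrobenzoate faster than the hindered acetate, giving 26.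

Further compounds
F1 | step 5 | 1-[(1S,2S)-2-[(1S)-1-hydroxyprop-2-en-1-yl]-2-methylcyclopent-3-en-1-yl]ethan-1-one | CC(=O)[C@H]1CC=C[C@]1(C)[C@@H](O)C=C
F2 | step 5 | 1-[(1S,5S)-5-acetyl-1-methylcyclopent-2-en-1-yl]prop-2-en-1-one | CC(=O)[C@H]1CC=C[C@]1(C)C(=O)C=C
F3 | step 14 | (R)-[(1R,3aS,4S,7R,7aS)-4-bromo-7-hydroxy-3a,7-dimethyl-2-oxooctahydro-1H-inden-1-yl][(1R,4S)-4-(bromomercurio)-1-hydroxy-3,3-dimethylcyclohexyl]methyl acetate | CC(=O)O[C@H]([C@@H]1C(=O)C[C@]2(C)[C@@H](Br)CC[C@@](C)(O)[C@@H]12)[C@@]1(O)CC[C@H]([Hg]Br)C(C)(C)C1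
F4 | step 15 | (R)-[(1S,2S,3aS,4S,7R,7aS)-4-bromo-2,7-dihydroxy-3a,7-dimethyloctahydro-1H-inden-1-yl][(1R,4S)-4-bromo-1-hydroxy-3,3-dimethylcyclohexyl]methyl acetate | CC(=O)O[C@H]([C@@H]1[C@@H](O)C[C@]2(C)[C@@H](Br)CC[C@@](C)(O)[C@@H]12)[C@@]1(O)CC[C@H](Br)C(C)(C)C1
F5 | step 15 | (1S,2R,3aS,4S,7R,7aS)-1-[(R)-acetoxy[(1R,4S)-4-bromo-1-hydroxy-3,3-dimethylcyclohexyl]methyl]-4-bromo-7-hydroxy-3a,7-dimethyloctahydro-1H-inden-2-yl 4-nitrobenzoate | CC(=O)O[C@H]([C@@H]1[C@H](OC(=O)c3ccc(cc3)[N+](=O)[O-])C[C@]2(C)[C@@H](Br)CC[C@@](C)(O)[C@@H]12)[C@@]1(O)CC[C@H](Br)C(C)(C)C1
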